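**Plan**

1. Germacranolide numbering is used. Ring A is the carbocycle C1–C10 (C2 OAc, C3=C4 carrying C15, C5=C6, C8 ester, C10 Me/OH). Ring B is the butenolide O–C6, C7=C11, C12=O, with C13H2OH on C11.
2. Retrosynthetic cuts: the O8 ester; ring A at C5=C6 (Horner–Wadsworth–Emmons closure between a C6 phosphonate on ring B and a C5 (Z)-enal); ring B at C7=C11; the chain at C2–C3 and C7–C8.
3. Enabling feature: the ring-B oxygen sits on C6, next to C7. C7=C11 can therefore be made by joining a C7 ketone to the α-carbon of an acyl group already on O6. Both carbons are electrophiles (C=O and the CCl2 of a 2,2-dichloro ester) and are united by polarity reversal with divalent chromium, which gives the tetrasubstituted alkene in the same operation and leaves the acidic C6–H phosphonate intact for ring A.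
4. Forward order: (R)-mevalonolactone (C8–C10, C1, C2) plus a (Z)-vinyllithium (C3–C5) gives the enone, then the C2 acetate. The C8 aldehyde plus ethynylphosphonate (C6, C7) gives the β-ketophosphonate, then the C6 diazo compound, then O–H insertion into the dichloro acid (C11–C13). Ring B closes (key step), then ring A, then O8 methacrylate and O13 deprotection.
5. Stereochemistry: C10 from the chiral pool; C2 by CBS reduction; C8 by catalytic asymmetric alkynylation; 3Z from anti-carbomagnesiation and iodination; 5E enforced by ring A. The helpers (two chlorines, the phosphonate, the silyl groups) are all lost on the way.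

Key step: step 17

Remark: 23–28 (and F2–F5) are mixtures of epimers at the phosphonate-bearing C6, which becomes sp2 in step 20; their SMILES carry no descriptor at C6.

**Route**

Step 1
Reactants: 1 prop-2-yn-1-ol
Product: 3 (Z)-3-iodo-2-methylprop-2-en-1-ol, via alkenylmagnesium alkoxide 2 (not isolated)
Conditions: MeMgBr (2.2 equiv), CuI (10 mol %), THF, −10 °C to rt; then I2, −10 °C
Reagents that add atoms: methylmagnesium bromide C[Mg]Br; iodine I-I
Why: Copper-catalysed anti-carbomagnesiation of the propargylic alkoxide puts methyl on C4 and magnesium on C3 cis to the CH2O group in a five-membered chelate (2), and iodinolysis with retention fixes the Z geometry needed for C3=C4.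

Step 2
Reactants: 3 (Z)-3-iodo-2-methylprop-2-en-1-ol
Product: 4 (Z)-tert-butyl[(3-iodo-2-methylprop-2-en-1-yl)oxy]dimethylsilane
Conditions: TBSCl, imidazole, CH2Cl2, rt
Reagents that add atoms: tert-butyldimethylsilyl chloride CC(C)(C)[Si](C)(C)Cl
Why: Routine silylation of a primary alcohol.

Step 3
Reactants: 5 methyl trichloroacetate
Product: 7 methyl 2,2-dichloro-3-hydroxypropanoate, via dichloro zinc enolate 6 (not isolated)
Conditions: Zn dust, TMSCl (cat.), paraformaldehyde, THF, 40 °C; aq. HCl work-up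
Reagents that add atoms: formaldehyde (as paraformaldehyde) C=O
Why: Reformatsky reaction: zinc inserts into one C–Cl bond and the enolate 6 adds to formaldehyde, giving C11–C13 with the two chlorines the key step needs.

Step 4
Reactants: 7 methyl 2,2-dichloro-3-hydroxypropanoate
Product: 8 methyl 3-(tert-butyldiphenylsilyloxy)-2,2-dichloropropanoate
Conditions: TBDPSCl, imidazole, DMF, rt
Reagents that add atoms: tert-butyldiphenylsilyl chloride CC(C)(C)[Si](Cl)(c1ccccc1)c1ccccc1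
Why: Silylation with a bulky group that is a poor leaving group in step 17 and outlasts the TBS and TES ethers in step 18.

Step 5
Reactants: 8 methyl 3-(tert-butyldiphenylsilyloxy)-2,2-dichloropropanoate
Product: 9 3-(tert-butyldiphenylsilyloxy)-2,2-dichloropropanoic acid
Conditions: LiOH, THF/H2O, 0 °C; then aq. HCl to pH 3
Reagents that add atoms: lithium hydroxide [Li+].[OH-]
Why: Saponification of the activated, non-enolisable dichloro ester should proceed at 0 °C without touching the silyl ether.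

Step 6
Reactants: 10 (R)-mevalonolactone
Product: 11 (3R)-3,5-dihydroxy-N-methoxy-N,3-dimethylpentanamide
Conditions: MeNH(OMe)·HCl, Me3Al, CH2Cl2, 0 °C to rt
Reagents that add atoms: N,O-dimethylhydroxylamine hydrochloride CNOC.Cl
Why: Weinreb aminolysis of the lactone by the aluminium amide opens the ring and leaves the chiral-pool C10 centre untouched.

Step 7
Reactants: 11 (3R)-3,5-dihydroxy-N-methoxy-N,3-dimethylpentanamide
Product: 12 (3R)-N-methoxy-N,3-dimethyl-3,5-bis(triethylsilyloxy)pentanamide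
Conditions: TESOTf (2.5 equiv), 2,6-lutidine, CH2Cl2, −78 to 0 °C
Reagents that add atoms: triethylsilyl trifluoromethanesulfonate CC[Si](CC)(CC)OS(=O)(=O)C(F)(F)F
Why: Silyl triflate silylation caps the primary and the hindered tertiary hydroxyl, the latter to prevent hemiketal formation with the later C7 ketone.

Step 8
Reactants: 4 (Z)-tert-butyl[(3-iodo-2-methylprop-2-en-1-yl)oxy]dimethylsilane; 12 (3R)-N-methoxy-N,3-dimethyl-3,5-bis(triethylsilyloxy)pentanamide
Product: 14 (2Z,6R)-1-(tert-butyldimethylsilyloxy)-2,6-dimethyl-6,8-bis(triethylsilyloxy)oct-2-en-4-one, via (Z)-vinyllithium 13 (not isolated)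
Conditions: 4, t-BuLi (2.0 equiv), Et2O, −78 °C; then 12, −78 to −20 °C
Reagents that add atoms: none
Why: Iodine–lithium exchange retains the alkene geometry and the vinyllithium 13 adds once to the amide (Weinreb ketone synthesis), so the Z C3=C4 bond is carried into the enone.

Step 9
Reactants: 14 (2Z,6R)-1-(tert-butyldimethylsilyloxy)-2,6-dimethyl-6,8-bis(triethylsilyloxy)oct-2-en-4-one
Product: 15 (2Z,4S,6R)-1-(tert-butyldimethylsilyloxy)-2,6-dimethyl-6,8-bis(triethylsilyloxy)oct-2-en-4-ol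
Conditions: (R)-Me-CBS oxazaborolidine (0.5 equiv), catecholborane, toluene, −78 °C
Reagents that add atoms: none
Why: Corey–Bakshi–Shibata reduction: with the alkenyl group as the large substituent, the (R)-oxazaborolidine should deliver hydride to the face that gives the 2S carbinol under reagent control.

Step 10
Reactants: 15 (2Z,4S,6R)-1-(tert-butyldimethylsilyloxy)-2,6-dimethyl-6,8-bis(triethylsilyloxy)oct-2-en-4-ol
Product: 16 (2Z,4S,6R)-1-(tert-butyldimethylsilyloxy)-2,6-dimethyl-6,8-bis(triethylsilyloxy)oct-2-en-4-yl acetate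
Conditions: Ac2O, pyridine, DMAP (cat.), CH2Cl2, 0 °C to rt
Reagents that add atoms: acetic anhydride CC(=O)OC(C)=O
Why: Acetylation installs the C2 acetate of the target, which then serves as the protecting group of O2.

Step 11
Reactants: 16 (2Z,4S,6R)-1-(tert-butyldimethylsilyloxy)-2,6-dimethyl-6,8-bis(triethylsilyloxy)oct-2-en-4-yl acetate
Product: 17 (3S,5S,6Z)-8-(tert-butyldimethylsilyloxy)-3,7-dimethyl-1-oxo-3-(triethylsilyloxy)oct-6-en-5-yl acetate
Conditions: (COCl)2, DMSO, CH2Cl2, −78 to −30 °C; then Et3N, −78 to 0 °C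
Reagents that add atoms: none
Why: Swern conditions cleave and oxidise a primary triethylsilyl ether directly to the aldehyde, while the tertiary TES ether, the TBS ether and the acetate should stay intact.

Step 12
Reactants: 17 (3S,5S,6Z)-8-(tert-butyldimethylsilyloxy)-3,7-dimethyl-1-oxo-3-(triethylsilyloxy)oct-6-en-5-yl acetate; 18 diethyl ethynylphosphonate
Product: 19 diethyl [(3R,5R,7S,8Z)-7-acetoxy-10-(tert-butyldimethylsilyloxy)-3-hydroxy-5,9-dimethyl-5-(triethylsilyloxy)dec-8-en-1-yn-1-yl]phosphonate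
Conditions: 18 (3 equiv), Me2Zn (3 equiv), ProPhenol ligand (20 mol %, the enantiomer that directs the alkynyl group to the Si face), Ph3PO (40 mol %), toluene, 4 °C
Reagents that add atoms: none
Why: Zinc–ProPhenol catalysed alkynylation of an aldehyde: the chiral dinuclear zinc complex should deliver the alkynyl group to the Si face and set C8 as R under reagent control, bringing in C7, C6 and the phosphonate.

Step 13
Reactants: 19 diethyl [(3R,5R,7S,8Z)-7-acetoxy-10-(tert-butyldimethylsilyloxy)-3-hydroxy-5,9-dimethyl-5-(triethylsilyloxy)dec-8-en-1-yn-1-yl]phosphonate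
Product: 20 diethyl [(3R,5S,7S,8Z)-7-acetoxy-3,10-bis(tert-butyldimethylsilyloxy)-5,9-dimethyl-5-(triethylsilyloxy)dec-8-en-1-yn-1-yl]phosphonate
Conditions: TBSOTf, 2,6-lutidine, CH2Cl2, −78 °C
Reagents that add atoms: tert-butyldimethylsilyl trifluoromethanesulfonate CC(C)(C)[Si](C)(C)OS(=O)(=O)C(F)(F)F
Why: Routine silylation of the propargylic alcohol.

Step 14
Reactants: 20 diethyl [(3R,5S,7S,8Z)-7-acetoxy-3,10-bis(tert-butyldimethylsilyloxy)-5,9-dimethyl-5-(triethylsilyloxy)dec-8-en-1-yn-1-yl]phosphonate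
Product: 21 diethyl [(3R,5S,7S,8Z)-7-acetoxy-3,10-bis(tert-butyldimethylsilyloxy)-5,9-dimethyl-2-oxo-5-(triethylsilyloxy)dec-8-en-1-yl]phosphonate
Conditions: Ph3PAuNTf2 (5 mol %), 1,4-dioxane/H2O (10:1), 50 °C
Reagents that add atoms: water O
Why: Gold-catalysed hydration of a 1-alkynylphosphonate puts oxygen on the alkyne carbon remote from phosphorus (C7) and should give the β-ketophosphonate.

Step 15
Reactants: 21 diethyl [(3R,5S,7S,8Z)-7-acetoxy-3,10-bis(tert-butyldimethylsilyloxy)-5,9-dimethyl-2-oxo-5-(triethylsilyloxy)dec-8-en-1-yl]phosphonate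
Product: 22 diethyl [(3R,5S,7S,8Z)-7-acetoxy-3,10-bis(tert-butyldimethylsilyloxy)-1-diazo-5,9-dimethyl-2-oxo-5-(triethylsilyloxy)dec-8-en-1-yl]phosphonate
Conditions: 4-acetamidobenzenesulfonyl azide, Et3N, MeCN, 0 °C to rt
Reagents that add atoms: 4-acetamidobenzenesulfonyl azide CC(=O)Nc1ccc(cc1)S(=O)(=O)N=[N+]=[N-]
Why: Regitz diazo transfer to the active methylene between the ketone and the phosphonate.

Step 16
Reactants: 22 diethyl [(3R,5S,7S,8Z)-7-acetoxy-3,10-bis(tert-butyldimethylsilyloxy)-1-diazo-5,9-dimethyl-2-oxo-5-(triethylsilyloxy)dec-8-en-1-yl]phosphonate; 9 3-(tert-butyldiphenylsilyloxy)-2,2-dichloropropanoic acid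
Product: 23 (3R,5S,7S,8Z)-7-acetoxy-3,10-bis(tert-butyldimethylsilyloxy)-1-(diethoxyphosphoryl)-5,9-dimethyl-2-oxo-5-(triethylsilyloxy)dec-8-en-1-yl 3-(tert-butyldiphenylsilyloxy)-2,2-dichloropropanoate
Conditions: 9 (1.3 equiv, slow addition), Rh2(OAc)4 (2 mol %), CH2Cl2, 40 °C
Reagents that add atoms: none
Why: Rhodium carbenoid O–H insertion into the carboxylic acid hangs the dichloroacyl group on O6; the new C6 centre is formed without control and is erased in step 20.

Step 17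
Reactants: 23 (3R,5S,7S,8Z)-7-acetoxy-3,10-bis(tert-butyldimethylsilyloxy)-1-(diethoxyphosphoryl)-5,9-dimethyl-2-oxo-5-(triethylsilyloxy)dec-8-en-1-yl 3-(tert-butyldiphenylsilyloxy)-2,2-dichloropropanoate
Product: 26 diethyl {3-[(1R,3S,5S,6Z)-5-acetoxy-1,8-bis(tert-butyldimethylsilyloxy)-3,7-dimethyl-3-(triethylsilyloxy)oct-6-en-1-yl]-4-[(tert-butyldiphenylsilyloxy)methyl]-5-oxo-2,5-dihydrofuran-2-yl}phosphonate, via chromium enolate 24 (not isolated), via chloro aldolate 25 (not isolated)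
Conditions: CrCl2 (6 equiv), THF, rt, argon
Reagents that add atoms: none
Why: Proposed new method: divalent chromium abstracts one chlorine of the 2,2-dichloro ester and a second equivalent traps the radical as the trivalent chromium enolate 24, which adds through C11 to the C7 ketone (5-exo-trig aldol closure of ring B through C7–C6–O6–C12–C11) to give the chloro aldolate 25; reduction of the remaining C11–Cl bond then triggers β-elimination of the chromium-bound C7 oxygen and gives the C7=C11 bond directly. The closest known reactions are the CrCl2 olefination of aldehydes with trihaloacetates and the CrCl2 aldol/β-elimination of 2,2-dichloro esters with aldehydes; new here is the intramolecular use on a ketone to give a tetrasubstituted butenolide. The event joins two electrophilic carbons (CCl2 and C=O) and needs no base, so the acidic C6–H and its phosphonate should survive. No stereocentre is formed: the alkene geometry is fixed by the five-membered ring and C6 stays an epimeric mixture. The step needs chemoselectivity for the C–Cl bonds over the ketone, the α-acyloxy ketone, the allylic acetate and the silyl ethers; CrCl2 reduces only activated halides, and the bulky silyloxy group on C13 is a poor leaving group, so its loss from 24 should be slower than the 5-exo closure.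

Step 18
Reactants: 26 diethyl {3-[(1R,3S,5S,6Z)-5-acetoxy-1,8-bis(tert-butyldimethylsilyloxy)-3,7-dimethyl-3-(triethylsilyloxy)oct-6-en-1-yl]-4-[(tert-butyldiphenylsilyloxy)methyl]-5-oxo-2,5-dihydrofuran-2-yl}phosphonate
Product: 27 diethyl {3-[(1R,3R,5S,6Z)-5-acetoxy-1,3,8-trihydroxy-3,7-dimethyloct-6-en-1-yl]-4-[(tert-butyldiphenylsilyloxy)methyl]-5-oxo-2,5-dihydrofuran-2-yl}phosphonate
Conditions: HF·pyridine, pyridine, THF, 0 °C to rt
Reagents that add atoms: none
Why: Fluoride desilylation should remove the two TBS ethers and the tertiary TES ether while the more robust primary TBDPS ether stays.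

Step 19
Reactants: 27 diethyl {3-[(1R,3R,5S,6Z)-5-acetoxy-1,3,8-trihydroxy-3,7-dimethyloct-6-en-1-yl]-4-[(tert-butyldiphenylsilyloxy)methyl]-5-oxo-2,5-dihydrofuran-2-yl}phosphonate
Product: 28 diethyl {3-[(1R,3R,5S,6Z)-5-acetoxy-1,3-dihydroxy-3,7-dimethyl-8-oxooct-6-en-1-yl]-4-[(tert-butyldiphenylsilyloxy)methyl]-5-oxo-2,5-dihydrofuran-2-yl}phosphonate
Conditions: TEMPO (20 mol %), PhI(OAc)2, CH2Cl2, rt
Reagents that add atoms: none
Why: TEMPO/PhI(OAc)2 oxidation is selective for the primary allylic alcohol over the secondary and tertiary hydroxyls and should not isomerise the Z enal.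

Step 20
Reactants: 28 diethyl {3-[(1R,3R,5S,6Z)-5-acetoxy-1,3-dihydroxy-3,7-dimethyl-8-oxooct-6-en-1-yl]-4-[(tert-butyldiphenylsilyloxy)methyl]-5-oxo-2,5-dihydrofuran-2-yl}phosphonate
Product: 29 (2S,3Z,5E,8R,10R)-2-acetoxy-13-(tert-butyldiphenylsilyloxy)-8,10-dihydroxygermacra-3,5,7(11)-trien-12,6-olide
Conditions: LiCl, i-Pr2NEt, MeCN (1 mM), rt
Reagents that add atoms: none
Why: Intramolecular Horner–Wadsworth–Emmons olefination of the lactone γ-phosphonate (as with phthalide 3-phosphonates) with the C5 aldehyde closes ring A; the ten-membered ring should accept only the C5=C6 isomer with C4 cis to C7 (5E), and both C6 epimers converge.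

Step 21
Reactants: 29 (2S,3Z,5E,8R,10R)-2-acetoxy-13-(tert-butyldiphenylsilyloxy)-8,10-dihydroxygermacra-3,5,7(11)-trien-12,6-olide
Product: 30 (2S,3Z,5E,8R,10S)-2-acetoxy-13-(tert-butyldiphenylsilyloxy)-10-hydroxy-8-(methacryloyloxy)germacra-3,5,7(11)-trien-12,6-olide
Conditions: methacrylic anhydride, Et3N, DMAP, CH2Cl2, 0 °C
Reagents that add atoms: methacrylic anhydride C=C(C)C(=O)OC(=O)C(C)=C
Why: DMAP-catalysed acylation should take the secondary C8 hydroxyl and leave the tertiary C10 hydroxyl.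

Step 22
Reactants: 30 (2S,3Z,5E,8R,10S)-2-acetoxy-13-(tert-butyldiphenylsilyloxy)-10-hydroxy-8-(methacryloyloxy)germacra-3,5,7(11)-trien-12,6-olide
Product: 31 (2S,3Z,5E,8R,10S)-2-acetoxy-10,13-dihydroxy-8-(methacryloyloxy)germacra-3,5,7(11)-trien-12,6-olide (CNP0246543.1)
Conditions: TBAF, AcOH (1:1), THF, 0 °C to rt
Reagents that add atoms: none
Why: Buffered fluoride desilylation should free the primary C13 hydroxyl without ester cleavage or acyl migration.

**Compound list**

1 | prop-2-yn-1-ol | C#CCO | starting material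
2 | alkenylmagnesium alkoxide | Br[Mg]/C=C(C)\CO[Mg]Br | intermediate
3 | (Z)-3-iodo-2-methylprop-2-en-1-ol | I/C=C(C)\CO | intermediate
4 | (Z)-tert-butyl[(3-iodo-2-methylprop-2-en-1-yl)oxy]dimethylsilane | I/C=C(C)\CO[Si](C)(C)C(C)(C)C | intermediate
5 | methyl trichloroacetate | COC(=O)C(Cl)(Cl)Cl | starting material
6 | dichloro zinc enolate | COC(=O)C(Cl)(Cl)[Zn]Cl | intermediate
7 | methyl 2,2-dichloro-3-hydroxypropanoate | COC(=O)C(Cl)(Cl)CO | intermediate
8 | methyl 3-(tert-butyldiphenylsilyloxy)-2,2-dichloropropanoate | COC(=O)C(Cl)(Cl)CO[Si](c1ccccc1)(c1ccccc1)C(C)(C)C | intermediate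
9 | 3-(tert-butyldiphenylsilyloxy)-2,2-dichloropropanoic acid | OC(=O)C(Cl)(Cl)CO[Si](c1ccccc1)(c1ccccc1)C(C)(C)C | intermediate
10 | (R)-mevalonolactone | C[C@@]1(O)CCOC(=O)C1 | starting material
11 | (3R)-3,5-dihydroxy-N-methoxy-N,3-dimethylpentanamide | OCC[C@@](C)(O)CC(=O)N(C)OC | intermediate
12 | (3R)-N-methoxy-N,3-dimethyl-3,5-bis(triethylsilyloxy)pentanamide | CC[Si](CC)(CC)OCC[C@@](C)(O[Si](CC)(CC)CC)CC(=O)N(C)OC | intermediate
13 | (Z)-vinyllithium | [Li]/C=C(C)\CO[Si](C)(C)C(C)(C)C | intermediate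
14 | (2Z,6R)-1-(tert-butyldimethylsilyloxy)-2,6-dimethyl-6,8-bis(triethylsilyloxy)oct-2-en-4-one | CC[Si](CC)(CC)OCC[C@@](C)(O[Si](CC)(CC)CC)CC(=O)/C=C(C)\CO[Si](C)(C)C(C)(C)C | intermediate
15 | (2Z,4S,6R)-1-(tert-butyldimethylsilyloxy)-2,6-dimethyl-6,8-bis(triethylsilyloxy)oct-2-en-4-ol | CC[Si](CC)(CC)OCC[C@@](C)(O[Si](CC)(CC)CC)C[C@H](O)/C=C(C)\CO[Si](C)(C)C(C)(C)C | intermediate
16 | (2Z,4S,6R)-1-(tert-butyldimethylsilyloxy)-2,6-dimethyl-6,8-bis(triethylsilyloxy)oct-2-en-4-yl acetate | CC[Si](CC)(CC)OCC[C@@](C)(O[Si](CC)(CC)CC)C[C@H](OC(C)=O)/C=C(C)\CO[Si](C)(C)C(C)(C)C | intermediate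
17 | (3S,5S,6Z)-8-(tert-butyldimethylsilyloxy)-3,7-dimethyl-1-oxo-3-(triethylsilyloxy)oct-6-en-5-yl acetate | O=CC[C@@](C)(O[Si](CC)(CC)CC)C[C@H](OC(C)=O)/C=C(C)\CO[Si](C)(C)C(C)(C)C | intermediate
18 | diethyl ethynylphosphonate | C#CP(=O)(OCC)OCC | starting material
19 | diethyl [(3R,5R,7S,8Z)-7-acetoxy-10-(tert-butyldimethylsilyloxy)-3-hydroxy-5,9-dimethyl-5-(triethylsilyloxy)dec-8-en-1-yn-1-yl]phosphonate | O[C@@H](C#CP(=O)(OCC)OCC)C[C@@](C)(O[Si](CC)(CC)CC)C[C@H](OC(C)=O)/C=C(C)\CO[Si](C)(C)C(C)(C)C | intermediate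
20 | diethyl [(3R,5S,7S,8Z)-7-acetoxy-3,10-bis(tert-butyldimethylsilyloxy)-5,9-dimethyl-5-(triethylsilyloxy)dec-8-en-1-yn-1-yl]phosphonate | CC(C)(C)[Si](C)(C)O[C@@H](C#CP(=O)(OCC)OCC)C[C@@](C)(O[Si](CC)(CC)CC)C[C@H](OC(C)=O)/C=C(C)\CO[Si](C)(C)C(C)(C)C | intermediate
21 | diethyl [(3R,5S,7S,8Z)-7-acetoxy-3,10-bis(tert-butyldimethylsilyloxy)-5,9-dimethyl-2-oxo-5-(triethylsilyloxy)dec-8-en-1-yl]phosphonate | CC(C)(C)[Si](C)(C)O[C@@H](C(=O)CP(=O)(OCC)OCC)C[C@@](C)(O[Si](CC)(CC)CC)C[C@H](OC(C)=O)/C=C(C)\CO[Si](C)(C)C(C)(C)C | intermediate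
22 | diethyl [(3R,5S,7S,8Z)-7-acetoxy-3,10-bis(tert-butyldimethylsilyloxy)-1-diazo-5,9-dimethyl-2-oxo-5-(triethylsilyloxy)dec-8-en-1-yl]phosphonate | CC(C)(C)[Si](C)(C)O[C@@H](C(=O)C(=[N+]=[N-])P(=O)(OCC)OCC)C[C@@](C)(O[Si](CC)(CC)CC)C[C@H](OC(C)=O)/C=C(C)\CO[Si](C)(C)C(C)(C)C | intermediate
23 | (3R,5S,7S,8Z)-7-acetoxy-3,10-bis(tert-butyldimethylsilyloxy)-1-(diethoxyphosphoryl)-5,9-dimethyl-2-oxo-5-(triethylsilyloxy)dec-8-en-1-yl 3-(tert-butyldiphenylsilyloxy)-2,2-dichloropropanoate | CC(C)(C)[Si](C)(C)O[C@@H](C(=O)C(OC(=O)C(Cl)(Cl)CO[Si](c1ccccc1)(c1ccccc1)C(C)(C)C)P(=O)(OCC)OCC)C[C@@](C)(O[Si](CC)(CC)CC)C[C@H](OC(C)=O)/C=C(C)\CO[Si](C)(C)C(C)(C)C | intermediate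
24 | chromium enolate | CC(C)(C)[Si](C)(C)O[C@@H](C(=O)C(OC(O[Cr](Cl)Cl)=C(Cl)CO[Si](c1ccccc1)(c1ccccc1)C(C)(C)C)P(=O)(OCC)OCC)C[C@@](C)(O[Si](CC)(CC)CC)C[C@H](OC(C)=O)/C=C(C)\CO[Si](C)(C)C(C)(C)C | intermediate
25 | chloro aldolate | CC(C)(C)[Si](C)(C)O[C@@H](C1(O[Cr](Cl)Cl)C(Cl)(CO[Si](c2ccccc2)(c2ccccc2)C(C)(C)C)C(=O)OC1P(=O)(OCC)OCC)C[C@@](C)(O[Si](CC)(CC)CC)C[C@H](OC(C)=O)/C=C(C)\CO[Si](C)(C)C(C)(C)C | intermediate
26 | diethyl {3-[(1R,3S,5S,6Z)-5-acetoxy-1,8-bis(tert-butyldimethylsilyloxy)-3,7-dimethyl-3-(triethylsilyloxy)oct-6-en-1-yl]-4-[(tert-butyldiphenylsilyloxy)methyl]-5-oxo-2,5-dihydrofuran-2-yl}phosphonate | CC(C)(C)[Si](C)(C)O[C@@H](C1=C(CO[Si](c2ccccc2)(c2ccccc2)C(C)(C)C)C(=O)OC1P(=O)(OCC)OCC)C[C@@](C)(O[Si](CC)(CC)CC)C[C@H](OC(C)=O)/C=C(C)\CO[Si](C)(C)C(C)(C)C | intermediate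
27 | diethyl {3-[(1R,3R,5S,6Z)-5-acetoxy-1,3,8-trihydroxy-3,7-dimethyloct-6-en-1-yl]-4-[(tert-butyldiphenylsilyloxy)methyl]-5-oxo-2,5-dihydrofuran-2-yl}phosphonate | O[C@@H](C1=C(CO[Si](c2ccccc2)(c2ccccc2)C(C)(C)C)C(=O)OC1P(=O)(OCC)OCC)C[C@@](C)(O)C[C@H](OC(C)=O)/C=C(C)\CO | intermediate
28 | diethyl {3-[(1R,3R,5S,6Z)-5-acetoxy-1,3-dihydroxy-3,7-dimethyl-8-oxooct-6-en-1-yl]-4-[(tert-butyldiphenylsilyloxy)methyl]-5-oxo-2,5-dihydrofuran-2-yl}phosphonate | O[C@@H](C1=C(CO[Si](c2ccccc2)(c2ccccc2)C(C)(C)C)C(=O)OC1P(=O)(OCC)OCC)C[C@@](C)(O)C[C@H](OC(C)=O)/C=C(C)\C=O | intermediate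
29 | (2S,3Z,5E,8R,10R)-2-acetoxy-13-(tert-butyldiphenylsilyloxy)-8,10-dihydroxygermacra-3,5,7(11)-trien-12,6-olide | O[C@@H]1C[C@@](C)(O)C[C@H](OC(C)=O)/C=C(C)\C=C2\OC(=O)C(CO[Si](c3ccccc3)(c3ccccc3)C(C)(C)C)=C21 | intermediate
30 | (2S,3Z,5E,8R,10S)-2-acetoxy-13-(tert-butyldiphenylsilyloxy)-10-hydroxy-8-(methacryloyloxy)germacra-3,5,7(11)-trien-12,6-olide | C=C(C)C(=O)O[C@@H]1C[C@@](C)(O)C[C@H](OC(C)=O)/C=C(C)\C=C2\OC(=O)C(CO[Si](c3ccccc3)(c3ccccc3)C(C)(C)C)=C21 | intermediate
31 | (2S,3Z,5E,8R,10S)-2-acetoxy-10,13-dihydroxy-8-(methacryloyloxy)germacra-3,5,7(11)-trien-12,6-olide (CNP0246543.1) | C=C(C)C(=O)O[C@@H]1C[C@@](C)(O)C[C@H](OC(C)=O)/C=C(C)\C=C2\OC(=O)C(CO)=C21 | target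

**Step count and risks**

Total step count: 22. Longest linear sequence: 17 steps (10 to 31 through steps 6–22; equally 1 to 31 through steps 1, 2 and 8–22).

Steps most likely to fail:

1. Step 17 (proposed new method). The chromium enolate may lose the silyloxy group by β-elimination before it cyclises, or the sequence may stop at the chloro aldolate without the second reduction and elimination. The fallback makes the same bond by a stepwise samarium Reformatsky reaction and dehydration, both known reaction types. It sets out from 22. Silylation of commercial 2-bromo-3-hydroxypropanoic acid (TBDPSCl, imidazole; then aqueous K2CO3 to cleave the silyl ester) would give 2-bromo-3-(tert-butyldiphenylsilyloxy)propanoic acid F1. Rh2(OAc)4-catalysed O–H insertion of 22 into F1 would give the α-bromo ester F2. SmI2 (2.2 equiv, THF, −78 °C) should then effect the intramolecular Reformatsky addition to the C7 ketone and give the β-hydroxy lactone F3. Dehydration (SOCl2, pyridine, 0 °C) toward the acidic C11–H would give the butenolide, and the route is rejoined at 26.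

2. Step 20. Ring strain in the ten-membered ring may divert the phosphonate anion to intermolecular olefination (oligomers), and the base may isomerise the Z enal. The fallback inverts the order of ring formation, so that the more flexible open-chain β-ketophosphonate cyclises before ring B exists. It sets out from 23. Buffered HF·pyridine at 0 °C should remove only the primary allylic TBS ether and give the primary alcohol F4. TEMPO/PhI(OAc)2 would give the (Z)-enal F5. Horner–Wadsworth–Emmons closure of the α-acyloxy β-ketophosphonate (LiCl, i-Pr2NEt, MeCN, high dilution) would give the ten-membered dienone enol ester F6. The CrCl2 olefination of step 17, now run on the ring, would give the silylated bicycle F7. HF·pyridine then removes the C8 TBS and C10 TES ethers, and the route is rejoined at 29.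

3. Step 12. The α-unbranched aldehyde may undergo self-aldol condensation, or the facial selectivity of the catalytic alkynylation may be poor. The fallback sets C8 by reduction instead. It sets out from 17. Addition of the lithium acetylide of 18 (LiHMDS, THF, −78 °C) would give the C8-epimeric alkynol mixture F8. Dess–Martin oxidation would give the ynone F9. Noyori asymmetric transfer hydrogenation (RuCl[(R,R)-TsDPEN](p-cymene), HCO2H/Et3N) should give the 8R alcohol, and the route is rejoined at 19.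

**Further compounds**

F1 | step 17 | 2-bromo-3-(tert-butyldiphenylsilyloxy)propanoic acid (racemic) | OC(=O)C(Br)CO[Si](c1ccccc1)(c1ccccc1)C(C)(C)C
F2 | step 17 | α-bromo ester analogue of 23 (Br and H in place of the two Cl) | CC(C)(C)[Si](C)(C)O[C@@H](C(=O)C(OC(=O)C(Br)CO[Si](c1ccccc1)(c1ccccc1)C(C)(C)C)P(=O)(OCC)OCC)C[C@@](C)(O[Si](CC)(CC)CC)C[C@H](OC(C)=O)/C=C(C)\CO[Si](C)(C)C(C)(C)C
F3 | step 17 | β-hydroxy lactone (C7 OH and C11 H; hydrate of 26) | CC(C)(C)[Si](C)(C)O[C@@H](C1(O)C(CO[Si](c2ccccc2)(c2ccccc2)C(C)(C)C)C(=O)OC1P(=O)(OCC)OCC)C[C@@](C)(O[Si](CC)(CC)CC)C[C@H](OC(C)=O)/C=C(C)\CO[Si](C)(C)C(C)(C)C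
F4 | step 20 | primary alcohol from 23 (O5 free) | CC(C)(C)[Si](C)(C)O[C@@H](C(=O)C(OC(=O)C(Cl)(Cl)CO[Si](c1ccccc1)(c1ccccc1)C(C)(C)C)P(=O)(OCC)OCC)C[C@@](C)(O[Si](CC)(CC)CC)C[C@H](OC(C)=O)/C=C(C)\CO
F5 | step 20 | (Z)-enal from F4 (C5 aldehyde) | CC(C)(C)[Si](C)(C)O[C@@H](C(=O)C(OC(=O)C(Cl)(Cl)CO[Si](c1ccccc1)(c1ccccc1)C(C)(C)C)P(=O)(OCC)OCC)C[C@@](C)(O[Si](CC)(CC)CC)C[C@H](OC(C)=O)/C=C(C)\C=O
F6 | step 20 | ten-membered dienone enol ester (ring A closed and ring B open) | CC(C)(C)[Si](C)(C)O[C@@H]1C[C@@](C)(O[Si](CC)(CC)CC)C[C@H](OC(C)=O)/C=C(C)\C=C(\OC(=O)C(Cl)(Cl)CO[Si](c2ccccc2)(c2ccccc2)C(C)(C)C)C1=O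
F7 | step 20 | 8-O-TBS 10-O-TES ether of 29 | CC(C)(C)[Si](C)(C)O[C@@H]1C[C@@](C)(O[Si](CC)(CC)CC)C[C@H](OC(C)=O)/C=C(C)\C=C2\OC(=O)C(CO[Si](c3ccccc3)(c3ccccc3)C(C)(C)C)=C21
F8 | step 12 | C8-epimeric mixture of 19 | OC(C#CP(=O)(OCC)OCC)C[C@@](C)(O[Si](CC)(CC)CC)C[C@H](OC(C)=O)/C=C(C)\CO[Si](C)(C)C(C)(C)C
F9 | step 12 | ynone (C8 ketone of 19) | O=C(C#CP(=O)(OCC)OCC)C[C@@](C)(O[Si](CC)(CC)CC)C[C@H](OC(C)=O)/C=C(C)\CO[Si](C)(C)C(C)(C)C
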